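**Retrosynthetic overview**

1. Locants: C1 (=CH2), C2 (OAc), C3–C4, C5 (CH2OAc), C6–C7, C8=C9(CH3), C10, C11, C12–C13, C14 (C–CH3), C15 (OH), C16 (OH). Rings: eleven-membered ring C1–C11, cyclohexene ring C (C8, C9, C10, C14, C15, C16), cyclopentane ring D (C10–C14).
2. Enabling feature: in ring C, C9 lies between C8 and C10, and C14–C15–C16 carries oxygen on C15 and C16. With C9 as a ketone and C14=C15(OR)–C16H=O as a 2-alkoxy enal, ring C is a bicyclo[3.3.1]nonan-9-one in disguise once a temporary C2–C8 bond makes C1/C2/C8/C9/C10/C11 a cyclohexanone (ring A). The C2 oxygen and the C8=C9 alkene are the retron for later retro-aldol cleavage of that bond.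
3. Key disconnections: C9–CH3 (Stille coupling of an enol triflate); C2–C8 (retro-aldol fragmentation that opens rings A and B into the eleven-membered ring and fixes the C8=C9 enolate); C10–C14 plus C8–C16 (tandem Michael–aldol annulation closing rings D and C); C7–C8 (intramolecular B-alkyl Suzuki coupling, ring B); C2–C3 (Grignard addition); C11–C12 (asymmetric conjugate addition to cyclohexenone).
4. Ring order: ring A is purchased (cyclohexenone); ring B in step 12; rings D and C together in step 18; rings A and B are merged into the eleven-membered ring in step 20. C5 comes from a rhodium-catalysed vinyl addition to furan-2(5H)-one, C11 from the copper-catalysed conjugate addition.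

Key step: step 18

Remark: temporary stereocentres (C1–H, tertiary C2, C8–H, the C9 carbinol, the acetal carbon) and the C14=C15 geometry are drawn as the expected major isomers; all are erased before the target and the route does not depend on them. Phosphonate 10 is racemic.
Remark: TBDPS = tert-butyldiphenylsilyl, PMB = 4-methoxybenzyl; descriptive names use the locants of the overview.

**Route**

Step 1
Reactants: 1 furan-2(5H)-one; 2 potassium vinyltrifluoroborate
Product: 3 (S)-4-vinyldihydrofuran-2(3H)-one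
Conditions: [Rh(cod)Cl]2 (3 mol %), (S)-BINAP, Et3N, toluene/H2O (10:1), 100 °C
Reagents that add atoms: none
Why: Rhodium-catalysed asymmetric 1,4-addition (Hayashi–Miyaura reaction) transfers the vinyl group to the butenolide, the BINAP enantiomer being chosen so that the catalyst-controlled enantioface gives the S lactone (future C5).

Step 2
Reactants: 3 (S)-4-vinyldihydrofuran-2(3H)-one
Product: 4 (S)-3-(hydroxymethyl)-1-(pyrrolidin-1-yl)pent-4-en-1-one
Conditions: pyrrolidine (3 equiv), THF, 40 °C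
Reagents that add atoms: pyrrolidine, C1CCNC1
Why: Aminolysis of the γ-lactone gives the hydroxy amide, which differentiates the two oxygenated chain ends without touching the stereocentre.

Step 3
Reactants: 4 (S)-3-(hydroxymethyl)-1-(pyrrolidin-1-yl)pent-4-en-1-one
Product: 5 (S)-3-(TBDPS-oxymethyl)-1-(pyrrolidin-1-yl)pent-4-en-1-one
Conditions: t-BuPh2SiCl, imidazole, DMF, 0 °C to rt
Reagents that add atoms: tert-butyl(chloro)diphenylsilane, CC(C)(C)[Si](Cl)(c1ccccc1)c1ccccc1
Why: Silyl ether formation protects the primary alcohol that will become the C5 CH2OAc oxygen.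

Step 4
Reactants: 5 (S)-3-(TBDPS-oxymethyl)-1-(pyrrolidin-1-yl)pent-4-en-1-one
Product: 6 (S)-3-(TBDPS-oxymethyl)pent-4-en-1-ol
Conditions: LiEt3BH (2.5 equiv), THF, 0 °C to rt
Reagents that add atoms: none
Why: Hydride reduction of the tertiary amide with LiEt3BH proceeds with C–N cleavage to the primary alcohol (amide reduction), leaving alkene and silyl ether intact.

Step 5
Reactants: 6 (S)-3-(TBDPS-oxymethyl)pent-4-en-1-ol
Product: 7 (S)-{[2-(2-bromoethyl)but-3-en-1-yl]oxy}(tert-butyl)diphenylsilane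
Conditions: CBr4, PPh3, CH2Cl2, 0 °C
Reagents that add atoms: tetrabromomethane, BrC(Br)(Br)Br
Why: The Appel reaction converts the primary alcohol into the bromide needed for the Grignard reagent.

Step 6
Reactants: 8 ethyl 2-diazo-2-(diethoxyphosphoryl)acetate; 9 (4-methoxyphenyl)methanol
Product: 10 ethyl 2-(diethoxyphosphoryl)-2-[(4-methoxybenzyl)oxy]acetate
Conditions: Rh2(OAc)4 (1 mol %), toluene, 80 °C
Reagents that add atoms: none
Why: Rhodium-carbenoid O–H insertion of the diazophosphonate into the benzylic alcohol gives the α-alkoxy phosphonate, whose stereocentre is lost in step 15.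

Step 7
Reactants: 11 cyclohex-2-en-1-one; 12 2-(2-bromoethyl)-2-methyl-1,3-dioxolane
Product: 15 (2R,3S)-2-(hydroxymethyl)-3-[2-(2-methyl-1,3-dioxolan-2-yl)ethyl]cyclohexan-1-one, via Grignard reagent 13 (not isolated), via magnesium enolate 14 (not isolated)
Conditions: Mg, THF (12 to 13); CuBr·SMe2 (5 mol %), Josiphos ligand (enantiomer that gives the 3S adduct), t-BuOMe, −75 °C; then CH2O (gas), −75 to −40 °C; aq. NH4Cl
Reagents that add atoms: formaldehyde, C=O
Why: Copper-catalysed asymmetric conjugate addition of the Grignard reagent sets C11 under ligand control, and the regiodefined magnesium enolate is trapped by formaldehyde (aldol reaction) anti to the new side chain, giving the trans C1/C11 relationship.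

Step 8
Reactants: 15 (2R,3S)-2-(hydroxymethyl)-3-[2-(2-methyl-1,3-dioxolan-2-yl)ethyl]cyclohexan-1-one
Product: 16 (2R,3S)-2-(TBDPS-oxymethyl)-3-[2-(2-methyl-1,3-dioxolan-2-yl)ethyl]cyclohexan-1-one
Conditions: t-BuPh2SiCl, imidazole, DMF, 0 °C
Reagents that add atoms: tert-butyl(chloro)diphenylsilane, CC(C)(C)[Si](Cl)(c1ccccc1)c1ccccc1
Why: Silyl ether formation protects the primary alcohol and suppresses retro-aldol loss of formaldehyde.

Step 9
Reactants: 16 (2R,3S)-2-(TBDPS-oxymethyl)-3-[2-(2-methyl-1,3-dioxolan-2-yl)ethyl]cyclohexan-1-one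
Product: 17 (5R,6R)-6-(TBDPS-oxymethyl)-5-[2-(2-methyl-1,3-dioxolan-2-yl)ethyl]cyclohex-2-en-1-one
Conditions: LiN(i-Pr)2, THF, −78 °C; then N-tert-butylbenzenesulfinimidoyl chloride, −78 °C
Reagents that add atoms: none
Why: Kinetic deprotonation at the unsubstituted α-CH2 (C8) followed by sulfinimidoyl chloride dehydrogenation (Mukaiyama dehydrogenation) installs the C8=C9 enone on the side remote from the substituents.

Step 10
Reactants: 17 (5R,6R)-6-(TBDPS-oxymethyl)-5-[2-(2-methyl-1,3-dioxolan-2-yl)ethyl]cyclohex-2-en-1-one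
Product: 18 (5R,6R)-6-(TBDPS-oxymethyl)-2-iodo-5-[2-(2-methyl-1,3-dioxolan-2-yl)ethyl]cyclohex-2-en-1-one
Conditions: I2, pyridine, CH2Cl2, rt
Reagents that add atoms: iodine, II
Why: α-Iodination of the enone by pyridine-mediated addition–iodination–elimination (Baylis–Hillman-type pathway) places the vinyl iodide on C8.

Step 11
Reactants: 18 (5R,6R)-6-(TBDPS-oxymethyl)-2-iodo-5-[2-(2-methyl-1,3-dioxolan-2-yl)ethyl]cyclohex-2-en-1-one; 7 (S)-{[2-(2-bromoethyl)but-3-en-1-yl]oxy}(tert-butyl)diphenylsilane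
Product: 20 (1S,5R,6R)-6-(TBDPS-oxymethyl)-2-iodo-5-[2-(2-methyl-1,3-dioxolan-2-yl)ethyl]-1-[(3S)-3-(TBDPS-oxymethyl)pent-4-en-1-yl]cyclohex-2-en-1-ol, via Grignard reagent 19 (not isolated)
Conditions: Mg, THF (7 to 19); CeCl3, THF, −78 °C; then 18, −78 to −40 °C
Reagents that add atoms: none
Why: Organocerium-mediated Grignard 1,2-addition to the enone carbonyl forms C2–C3, attack anti to the neighbouring CH2OTBDPS group setting the temporary C2 carbinol.

Step 12
Reactants: 20 iodo allylic alcohol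
Product: 22 bicyclic allylic alcohol (rings A and B; tertiary C2–OH at the ring fusion; C8=C9), via alkylborane 21 (not isolated)
Conditions: 9-BBN dimer, THF, rt; then Pd(dppf)Cl2 (10 mol %), AsPh3, Cs2CO3, DMF/H2O, 50 °C
Reagents that add atoms: none
Why: Chemoselective hydroboration of the terminal alkene and intramolecular B-alkyl Suzuki–Miyaura coupling with the vinyl iodide form C7–C8 and close the seven-membered ring B.

Step 13
Reactants: 22 bicyclic allylic alcohol
Product: 23 bicyclic diol (secondary C9–OH; C8–H; trans ring fusion; ketal intact)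
Conditions: BH3·THF, THF, 0 °C to rt; then NaOH, H2O2, 0 °C
Reagents that add atoms: hydrogen peroxide, OO
Why: Hydroboration–oxidation of the trisubstituted C8=C9 alkene places oxygen on the less substituted C9 by syn addition anti to the C2 hydroxyl, the two new centres being temporary (C9 is oxidised and C8 enolised later).

Step 14
Reactants: 23 bicyclic diol
Product: 24 diol methyl ketone (C14 ketone unmasked)
Conditions: PPTS, acetone/H2O (10:1), 50 °C
Reagents that add atoms: water, O
Why: Mild acid-catalysed acetal hydrolysis releases the C14 methyl ketone while the silyl ethers and both alcohols survive.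

Step 15
Reactants: 24 diol methyl ketone; 10 ethyl 2-(diethoxyphosphoryl)-2-[(4-methoxybenzyl)oxy]acetate
Product: 25 ethyl 2-(PMB-oxy)enoate (C14=C15 with C16 as the ester; drawn Z)
Conditions: NaH (5 equiv), 10 (3 equiv), THF, 0 to 50 °C
Reagents that add atoms: none
Why: Horner–Wadsworth–Emmons olefination of the methyl ketone with the α-alkoxy phosphonate anion (excess base covers the two hydroxyls) builds C14=C15–C16, either alkene isomer being usable.

Step 16
Reactants: 25 ethyl 2-(PMB-oxy)enoate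
Product: 26 triol (C16 allylic alcohol)
Conditions: i-Bu2AlH (6 equiv), CH2Cl2, −78 °C
Reagents that add atoms: none
Why: 1,2-Reduction of the unsaturated ester with i-Bu2AlH at low temperature gives the allylic alcohol without touching the enol ether.

Step 17
Reactants: 26 triol
Product: 27 keto enal (C9 ketone; tertiary C2–OH; C14=C15(OPMB)–C16H=O)
Conditions: Dess–Martin periodinane (3 equiv), NaHCO3, CH2Cl2, 0 °C to rt
Reagents that add atoms: none
Why: Dess–Martin oxidation converts the C9 carbinol into the ketone and the allylic alcohol into the 2-alkoxy enal in one operation, the tertiary C2 hydroxyl being inert.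

Step 18
Reactants: 27 keto enal
Product: 29 tetracyclic ketol (rings A–D; bridging C9 ketone; equatorial C16–OH; C15–OPMB; C2–OH), via Michael adduct 28 (not isolated)
Conditions: t-BuOK (0.3 equiv), t-BuOH/THF (1:4), 0 °C to rt; aq. NH4Cl
Reagents that add atoms: none
Why: Proposed new method: a base-mediated intramolecular Michael–aldol α,α′-annulation, in which the C10 enolate of the ring A ketone adds to C14 of the tethered 2-alkoxy enal (5-exo-trig, closes ring D, creates the quaternary C14) and, after proton transfer, the C8 enolate adds to the C16 aldehyde of 28 (6-exo-trig aldol, closes ring C); the closest known reaction type is the Michael–aldol annulation of cyclohexanones with acrolein or methacrolein to 2-hydroxybicyclo[3.3.1]nonan-9-ones, here made doubly intramolecular and extended to a 2-alkoxy-3,3-disubstituted enal. C10 is set by the two-carbon tether from C11, which can deliver C14 only to the cis face of ring A (cis C10–H/C11–H), and C14 is set because only the epimer with C15 over ring A (CH3 cis to C10–H, reached through a chelated synclinal transition state) can close ring C, the other being returned by retro-Michael reaction. C15 (α to the aldehyde in 28) and C16 (reversible aldol) settle in the trans-diequatorial arrangement, since an endo C15 substituent clashes with C1–H across the bicyclo[3.3.1] core and an axial C16 hydroxyl is syn-diaxial to the C14 methyl group. The step needs C10 rather than C8 as Michael donor and an intact C2–C8 bond: five-membered closure from C10 outpaces seven-membered closure from C8, and retro-aldol opening of the tertiary carbinol to an eleven-membered diketone is uphill under catalytic base. Both alkene isomers of 27 converge because the C14=C15 geometry disappears in the enolate of 28.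

Step 19
Reactants: 29 tetracyclic ketol
Product: 30 p-methoxybenzylidene acetal (C15–O/C16–O dioxolane; free C2–OH; C9 ketone)
Conditions: DDQ (1.2 equiv), 4 Å molecular sieves, CH2Cl2, 0 °C
Reagents that add atoms: none
Why: DDQ oxidation of the PMB ether to its oxocarbenium ion and capture by the vicinal C16 hydroxyl (oxidative acetalisation) ties C15–O and C16–O into one acetal, which also blocks retro-aldol opening at C16.

Step 20
Reactants: 30 p-methoxybenzylidene acetal
Product: 32 enol triflate (eleven-membered ring; C2 ketone; C8=C9–OTf), via potassium enolate 31 (not isolated)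
Conditions: KN(SiMe3)2 (1.1 equiv), PhNTf2 (1.3 equiv), THF, −78 to −30 °C
Reagents that add atoms: N-phenylbis(trifluoromethanesulfonimide), O=S(=O)(N(c1ccccc1)S(=O)(=O)C(F)(F)F)C(F)(F)F
Why: Deprotonation of the tertiary C2 hydroxyl triggers retro-aldol fragmentation of the temporary C2–C8 bond (the bridging C9 ketone accepts the electrons), which merges rings A and B into the eleven-membered ring and gives the C8=C9 enolate regiospecifically for O-triflation, the alkene geometry being fixed by ring C.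

Step 21
Reactants: 32 enol triflate
Product: 33 methyl alkene ketone (C9–CH3; C2 ketone; C1–CH2OTBDPS)
Conditions: Me4Sn, Pd(PPh3)4 (10 mol %), LiCl, DMF, 80 °C
Reagents that add atoms: tetramethylstannane, C[Sn](C)(C)C
Why: Stille coupling of the enol triflate with tetramethylstannane (LiCl-assisted) installs the C9 methyl group without moving the alkene.

Step 22
Reactants: 33 methyl alkene ketone
Product: 34 α-methylene ketone (C1=CH2; C2 ketone)
Conditions: DBU, MeCN, 40 °C
Reagents that add atoms: none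
Why: E1cB elimination of silanolate from the β-silyloxy ketone creates the exocyclic methylene on C1, conjugated to the C2 ketone.

Step 23
Reactants: 34 α-methylene ketone
Product: 35 (2S)-allylic alcohol
Conditions: (R)-2-methyl-CBS-oxazaborolidine (0.5 equiv), catecholborane, toluene, −78 °C
Reagents that add atoms: none
Why: Corey–Bakshi–Shibata reduction delivers hydride 1,2 to the enone under catalyst control (the α-methylene side acting as the large group), which with the R catalyst should set the 2S carbinol.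

Step 24
Reactants: 35 (2S)-allylic alcohol
Product: 36 diol (C2–OH and C5 CH2OH)
Conditions: Bu4NF, AcOH, THF, rt
Reagents that add atoms: none
Why: Fluoride-mediated desilylation frees the primary alcohol on C5 while the acetal and the allylic alcohol are untouched.

Step 25
Reactants: 36 diol
Product: 37 diacetate acetal
Conditions: Ac2O, pyridine, DMAP, CH2Cl2, rt
Reagents that add atoms: acetic anhydride, CC(=O)OC(C)=O
Why: DMAP-catalysed acylation of both hydroxyls installs the two acetates of the target.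

Step 26
Reactants: 37 diacetate acetal
Product: 38 CNP0193272.1
Conditions: AcOH/THF/H2O (3:1:1), 40 °C
Reagents that add atoms: none
Why: Mild aqueous acid hydrolyses the p-methoxybenzylidene acetal (acetal hydrolysis) to release the C15/C16 diol without cleaving the acetates.

**Compound list**

1 | furan-2(5H)-one | O=C1C=CCO1 | starting material
2 | potassium vinyltrifluoroborate | [K+].C=C[B-](F)(F)F | starting material
3 | (S)-4-vinyldihydrofuran-2(3H)-one | O=C1C[C@@H](C=C)CO1 | intermediate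
4 | (S)-3-(hydroxymethyl)-1-(pyrrolidin-1-yl)pent-4-en-1-one | O=C(C[C@@H](C=C)CO)N1CCCC1 | intermediate
5 | (S)-3-(TBDPS-oxymethyl)-1-(pyrrolidin-1-yl)pent-4-en-1-one | O=C(C[C@@H](C=C)CO[Si](c1ccccc1)(c2ccccc2)C(C)(C)C)N3CCCC3 | intermediate
6 | (S)-3-(TBDPS-oxymethyl)pent-4-en-1-ol | OCC[C@@H](C=C)CO[Si](c1ccccc1)(c2ccccc2)C(C)(C)C | intermediate
7 | (S)-{[2-(2-bromoethyl)but-3-en-1-yl]oxy}(tert-butyl)diphenylsilane | BrCC[C@@H](C=C)CO[Si](c1ccccc1)(c2ccccc2)C(C)(C)C | intermediate
8 | ethyl 2-diazo-2-(diethoxyphosphoryl)acetate | CCOC(=O)C(=[N+]=[N-])P(=O)(OCC)OCC | starting material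
9 | (4-methoxyphenyl)methanol | COc1ccc(CO)cc1 | starting material
10 | ethyl 2-(diethoxyphosphoryl)-2-[(4-methoxybenzyl)oxy]acetate (racemic) | CCOC(=O)C(OCc1ccc(OC)cc1)P(=O)(OCC)OCC | intermediate
11 | cyclohex-2-en-1-one | O=C1C=CCCC1 | starting material
12 | 2-(2-bromoethyl)-2-methyl-1,3-dioxolane | CC1(CCBr)OCCO1 | starting material
13 | [2-(2-methyl-1,3-dioxolan-2-yl)ethyl]magnesium bromide | CC1(CC[Mg]Br)OCCO1 | intermediate
14 | bromomagnesium (S)-3-[2-(2-methyl-1,3-dioxolan-2-yl)ethyl]cyclohex-1-en-1-olate | Br[Mg]OC1=C[C@H](CCC2(C)OCCO2)CCC1 | intermediate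
15 | (2R,3S)-2-(hydroxymethyl)-3-[2-(2-methyl-1,3-dioxolan-2-yl)ethyl]cyclohexan-1-one | O=C1CCC[C@@H](CCC2(C)OCCO2)[C@@H]1CO | intermediate
16 | (2R,3S)-2-(TBDPS-oxymethyl)-3-[2-(2-methyl-1,3-dioxolan-2-yl)ethyl]cyclohexan-1-one | O=C1CCC[C@@H](CCC2(C)OCCO2)[C@@H]1CO[Si](c3ccccc3)(c4ccccc4)C(C)(C)C | intermediate
17 | (5R,6R)-6-(TBDPS-oxymethyl)-5-[2-(2-methyl-1,3-dioxolan-2-yl)ethyl]cyclohex-2-en-1-one | O=C1C=CC[C@@H](CCC2(C)OCCO2)[C@@H]1CO[Si](c3ccccc3)(c4ccccc4)C(C)(C)C | intermediate
18 | (5R,6R)-6-(TBDPS-oxymethyl)-2-iodo-5-[2-(2-methyl-1,3-dioxolan-2-yl)ethyl]cyclohex-2-en-1-one | O=C1C(I)=CC[C@@H](CCC2(C)OCCO2)[C@@H]1CO[Si](c3ccccc3)(c4ccccc4)C(C)(C)C | intermediate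
19 | (S)-[3-(TBDPS-oxymethyl)pent-4-en-1-yl]magnesium bromide | Br[Mg]CC[C@@H](C=C)CO[Si](c1ccccc1)(c2ccccc2)C(C)(C)C | intermediate
20 | iodo allylic alcohol: (1S,5R,6R)-6-(TBDPS-oxymethyl)-2-iodo-5-[2-(2-methyl-1,3-dioxolan-2-yl)ethyl]-1-[(3S)-3-(TBDPS-oxymethyl)pent-4-en-1-yl]cyclohex-2-en-1-ol | O[C@]1(CC[C@@H](C=C)CO[Si](c2ccccc2)(c3ccccc3)C(C)(C)C)C(I)=CC[C@@H](CCC4(C)OCCO4)[C@@H]1CO[Si](c5ccccc5)(c6ccccc6)C(C)(C)C | intermediate
21 | alkylborane: C7 B-alkyl-9-BBN adduct of 20 | O[C@]1(CC[C@@H](CCB2C3CCCC2CCC3)CO[Si](c4ccccc4)(c5ccccc5)C(C)(C)C)C(I)=CC[C@@H](CCC6(C)OCCO6)[C@@H]1CO[Si](c7ccccc7)(c8ccccc8)C(C)(C)C | intermediate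
22 | bicyclic allylic alcohol (rings A and B; tertiary C2–OH; C8=C9; C3 trans to the C1 side chain) | O[C@]12CC[C@H](CO[Si](c3ccccc3)(c4ccccc4)C(C)(C)C)CCC1=CC[C@@H](CCC5(C)OCCO5)[C@@H]2CO[Si](c6ccccc6)(c7ccccc7)C(C)(C)C | intermediate
23 | bicyclic diol (C9–OH trans to C2–OH; C8–H; trans ring fusion) | O[C@]12CC[C@H](CO[Si](c3ccccc3)(c4ccccc4)C(C)(C)C)CC[C@@H]1[C@@H](O)C[C@@H](CCC5(C)OCCO5)[C@@H]2CO[Si](c6ccccc6)(c7ccccc7)C(C)(C)C | intermediate
24 | diol methyl ketone (C14 ketone) | O[C@]12CC[C@H](CO[Si](c3ccccc3)(c4ccccc4)C(C)(C)C)CC[C@@H]1[C@@H](O)C[C@@H](CCC(C)=O)[C@@H]2CO[Si](c5ccccc5)(c6ccccc6)C(C)(C)C | intermediate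
25 | ethyl (Z)-2-(PMB-oxy)enoate (C14=C15; C16 ester) | O[C@]12CC[C@H](CO[Si](c3ccccc3)(c4ccccc4)C(C)(C)C)CC[C@@H]1[C@@H](O)C[C@@H](CC/C(C)=C(\OCc5ccc(OC)cc5)C(=O)OCC)[C@@H]2CO[Si](c6ccccc6)(c7ccccc7)C(C)(C)C | intermediate
26 | triol (C16 allylic alcohol) | O[C@]12CC[C@H](CO[Si](c3ccccc3)(c4ccccc4)C(C)(C)C)CC[C@@H]1[C@@H](O)C[C@@H](CC/C(C)=C(\OCc5ccc(OC)cc5)CO)[C@@H]2CO[Si](c6ccccc6)(c7ccccc7)C(C)(C)C | intermediate
27 | keto enal (C9 ketone; tertiary C2–OH; 2-(PMB-oxy) enal C14=C15–C16) | O[C@]12CC[C@H](CO[Si](c3ccccc3)(c4ccccc4)C(C)(C)C)CC[C@@H]1C(=O)C[C@@H](CC/C(C)=C(\OCc5ccc(OC)cc5)C=O)[C@@H]2CO[Si](c6ccccc6)(c7ccccc7)C(C)(C)C | intermediate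
28 | Michael adduct (C10–C14 formed; ring D closed; C16 aldehyde) | O[C@]12CC[C@H](CO[Si](c3ccccc3)(c4ccccc4)C(C)(C)C)CC[C@@H]1C(=O)[C@@H]5[C@@H](CC[C@]5(C)[C@@H](OCc6ccc(OC)cc6)C=O)[C@@H]2CO[Si](c7ccccc7)(c8ccccc8)C(C)(C)C | intermediate
29 | tetracyclic ketol (rings A–D; bridging C9 ketone; C16–OH; C15–OPMB; C2–OH) | O[C@]12CC[C@H](CO[Si](c5ccccc5)(c6ccccc6)C(C)(C)C)CC[C@]13C(=O)[C@@H]4[C@@H](CC[C@]4(C)[C@@H](OCc7ccc(OC)cc7)[C@@H]3O)[C@@H]2CO[Si](c8ccccc8)(c9ccccc9)C(C)(C)C | intermediate
30 | p-methoxybenzylidene acetal of 29 (C15–O/C16–O) | O[C@]12CC[C@H](CO[Si](c5ccccc5)(c6ccccc6)C(C)(C)C)CC[C@]13C(=O)[C@@H]4[C@@H](CC[C@]4(C)[C@H]7O[C@@H](c8ccc(OC)cc8)O[C@H]37)[C@@H]2CO[Si](c5ccccc5)(c6ccccc6)C(C)(C)C | intermediate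
31 | potassium enolate (C8=C9–OK; C2 ketone; eleven-membered ring) | O=C1CC[C@H](CO[Si](c5ccccc5)(c6ccccc6)C(C)(C)C)CCC2=C([O-])[C@@H]3[C@@H](CC[C@]3(C)[C@H]4O[C@@H](c7ccc(OC)cc7)O[C@H]24)[C@@H]1CO[Si](c5ccccc5)(c6ccccc6)C(C)(C)C.[K+] | intermediate
32 | enol triflate (C8=C9–OTf; C2 ketone) | O=C1CC[C@H](CO[Si](c5ccccc5)(c6ccccc6)C(C)(C)C)CCC2=C(OS(=O)(=O)C(F)(F)F)[C@@H]3[C@@H](CC[C@]3(C)[C@H]4O[C@@H](c7ccc(OC)cc7)O[C@H]24)[C@@H]1CO[Si](c5ccccc5)(c6ccccc6)C(C)(C)C | intermediate
33 | methyl alkene ketone (C9–CH3; C2 ketone; C1–CH2OTBDPS) | O=C1CC[C@H](CO[Si](c5ccccc5)(c6ccccc6)C(C)(C)C)CCC2=C(C)[C@@H]3[C@@H](CC[C@]3(C)[C@H]4O[C@@H](c7ccc(OC)cc7)O[C@H]24)[C@@H]1CO[Si](c5ccccc5)(c6ccccc6)C(C)(C)C | intermediate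
34 | α-methylene ketone (C1=CH2; C2 ketone) | C=C1C(=O)CC[C@H](CO[Si](c5ccccc5)(c6ccccc6)C(C)(C)C)CCC2=C(C)[C@@H]3[C@H]1CC[C@]3(C)[C@H]4O[C@@H](c7ccc(OC)cc7)O[C@H]24 | intermediate
35 | (2S)-allylic alcohol | C=C1[C@@H](O)CC[C@H](CO[Si](c5ccccc5)(c6ccccc6)C(C)(C)C)CCC2=C(C)[C@@H]3[C@H]1CC[C@]3(C)[C@H]4O[C@@H](c7ccc(OC)cc7)O[C@H]24 | intermediate
36 | diol (C2–OH; C5 CH2OH) | C=C1[C@@H](O)CC[C@H](CO)CCC2=C(C)[C@@H]3[C@H]1CC[C@]3(C)[C@H]4O[C@@H](c7ccc(OC)cc7)O[C@H]24 | intermediate
37 | diacetate acetal | C=C1[C@@H](OC(C)=O)CC[C@H](COC(C)=O)CCC2=C(C)[C@@H]3[C@H]1CC[C@]3(C)[C@H]4O[C@@H](c7ccc(OC)cc7)O[C@H]24 | intermediate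
38 | CNP0193272.1 | C=C1[C@@H](OC(C)=O)CC[C@H](COC(C)=O)CCC2=C(C)[C@@H]3[C@H]1CC[C@]3(C)[C@@H](O)[C@@H]2O | target

**Step count and risks**

Total step count: 26. Longest linear sequence: 21 steps (steps 1–5, then 11–26).

Steps most likely to fail:

Step 18 (proposed method). The conjugate addition to the electron-rich, fully substituted enal carbon may be too slow; the tertiary carbinol may open by premature retro-aldol reaction; the reversible seven-membered aldol from C10 may dehydrate. Fallback with known chemistry: from 27, soft enolisation (Me3SiOTf, Et3N, CH2Cl2, −78 °C) should give the bis(trimethylsilyl) derivative F1 (C2–OSiMe3 and the less hindered C9=C10 silyl enol ether). A Lewis-acid-promoted intramolecular Mukaiyama–Michael addition (TiCl4, CH2Cl2, −78 °C, dilute HCl work-up) then forms C10–C14 and gives 28 as an isolated compound. A separate aldol closure (K2CO3, MeOH, 0 °C) returns to the route at 29.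

Step 20. The alkoxide may fail to fragment at low temperature, or proton transfer from the newly formed C2 ketone may scramble the enolate before O-sulfonylation. Fallback: from 30, MeMgBr with CeCl3 (THF, −78 °C) should add to the C9 ketone from the ring A face, anti to the C14 methyl group, to give the C9 methyl carbinol F2, whose C9–O bond is antiperiplanar to C2–C8. Ionisation of that carbinol (Tf2O, 2,6-di-tert-butyl-4-methylpyridine, CH2Cl2, −78 °C) should trigger a Grob fragmentation that forms the C8=C9(CH3) alkene and the C2 ketone directly, rejoining the route at 33.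

Step 23. Hydride delivery to the C2 ketone in the flexible eleven-membered ring may show poor facial selectivity (catalyst and ring conformation mismatched), or conjugate reduction may compete. Fallback: from 34, Luche reduction (NaBH4, CeCl3·7H2O, MeOH, −78 °C) under substrate control. If it gives mainly the (2R)-allylic alcohol F3, a Mitsunobu reaction with acetic acid (PPh3, DIAD, AcOH, toluene, 0 °C) inverts C2 and installs the acetate in one operation, giving the (2S)-acetate silyl ether F4. Desilylation (Bu4NF, AcOH, THF) gives the acetate alcohol F5, and acetylation (Ac2O, pyridine, DMAP) rejoins the route at 37.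

Further compounds
F1 | step 18 | bis(trimethylsilyl) derivative of 27 (C2–OSiMe3; C9=C10 silyl enol ether) | C[Si](C)(C)O[C@]12CC[C@H](CO[Si](c3ccccc3)(c4ccccc4)C(C)(C)C)CC[C@@H]1C(O[Si](C)(C)C)=C[C@@H](CC/C(C)=C(\OCc5ccc(OC)cc5)C=O)[C@@H]2CO[Si](c6ccccc6)(c7ccccc7)C(C)(C)C
F2 | step 20 | C9 methyl carbinol of 30 (C9–OH on the ring C side) | O[C@]12CC[C@H](CO[Si](c5ccccc5)(c6ccccc6)C(C)(C)C)CC[C@]13[C@@](C)(O)[C@@H]4[C@@H](CC[C@]4(C)[C@H]7O[C@@H](c8ccc(OC)cc8)O[C@H]37)[C@@H]2CO[Si](c5ccccc5)(c6ccccc6)C(C)(C)C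
F3 | step 23 | (2R)-allylic alcohol (C2 epimer of 35) | C=C1[C@H](O)CC[C@H](CO[Si](c5ccccc5)(c6ccccc6)C(C)(C)C)CCC2=C(C)[C@@H]3[C@H]1CC[C@]3(C)[C@H]4O[C@@H](c7ccc(OC)cc7)O[C@H]24
F4 | step 23 | (2S)-acetate silyl ether | C=C1[C@@H](OC(C)=O)CC[C@H](CO[Si](c5ccccc5)(c6ccccc6)C(C)(C)C)CCC2=C(C)[C@@H]3[C@H]1CC[C@]3(C)[C@H]4O[C@@H](c7ccc(OC)cc7)O[C@H]24
F5 | step 23 | (2S)-acetate alcohol (C5 CH2OH) | C=C1[C@@H](OC(C)=O)CC[C@H](CO)CCC2=C(C)[C@@H]3[C@H]1CC[C@]3(C)[C@H]4O[C@@H](c7ccc(OC)cc7)O[C@H]24
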